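**Retrosynthetic overview** (quinone numbered C1(=O), C2(CH3), C3(OCH3), C4(=O), C5(side chain), C6(H))
1. The angelate ester, the silyl ether and the quinone oxidation level are end-game adjustments, so the real target is the (S)-silyloxy hydroquinone.
2. Feature used: C6 (the only ring C–H), its neighbour C5 and the exocyclic C(=CH2) carbon on C5 form a buta-1,3-dien-2-yl unit, CH2=C(–)–C(=CH2)–. C1, C2, C3 and C4 are the four carbons of 3-methoxy-4-methylcyclobutenedione.
3. Only one ring is built, the six-membered carbocycle. It forms by 4π opening of a 4-dienyl-4-hydroxycyclobutenone and 6π closure, which makes the C1–C6 bond.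
4. The cyclobutenone comes from the dione (dimethyl squarate plus MeLi) and a 2-lithio-1,3-diene. The anion is generated from a vinylstannane by tin–lithium exchange, because HBr addition to an enyne would not spare the trisubstituted alkene or the silyl ether.
5. 2,3-Bis(trimethylstannyl)butadiene serves twice as a vinyl-anion source: exchange and acylation with a Weinreb amide, CBS reduction to set the (S)-carbinol, silylation, then a second exchange and addition to the dione.

Key step: step 8

Remark on the chemistry: the carbinol carbon created when the dienyllithium adds to the dione forms as a mixture of epimers and is written without a descriptor, because it becomes an sp2 ring carbon in the key step. Dimethyl squarate, 1,4-dichlorobut-2-yne, hexamethylditin, 4-methylpent-3-enoic acid and angelic acid are taken as commercial.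

**Step 1**
Reactants: 1 dimethyl squarate
Product: 4 3-methoxy-4-methylcyclobut-3-ene-1,2-dione, via lithium alkoxide 2 (not isolated), via trifluoroacetate 3 (not isolated)
Conditions: MeLi, THF, −78 °C; (CF3CO)2O, −78 °C; then H2O, −78 °C → rt
Reagents that add atoms: methyllithium, [Li]C; water, O
Why: 1,2-addition of MeLi to one of the two equivalent carbonyls, O-trifluoroacetylation and methoxy-assisted ionisation/hydrolysis (the standard squarate ester to alkylcyclobutenedione sequence) should expel methanol and restore the dione.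

**Step 2**
Reactants: 5 1,4-dichlorobut-2-yne
Product: 7 2,3-bis(trimethylstannyl)buta-1,3-diene, via allenyl chloride 6 (not isolated)
Conditions: Me6Sn2, MeLi, THF, −20 °C; CuBr·SMe2, −78 °C; then 5, −78 → 0 °C
Reagents that add atoms: hexamethylditin, C[Sn](C)(C)[Sn](C)(C)C
Why: Two successive SN2′ displacements by the soft stannylcopper reagent (propargylic chloride to allenylstannane, then attack at the central allene carbon of the allenylmethyl chloride) should place both tin atoms on the inner diene carbons, whereas the bare stannyllithium would favour direct SN2 substitution.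

**Step 3**
Reactants: 8 4-methylpent-3-enoic acid
Product: 10 N-methoxy-N,4-dimethylpent-3-enamide, via acyl imidazole 9 (not isolated)
Conditions: 1,1′-carbonyldiimidazole, CH2Cl2, rt; then MeNH(OMe)·HCl, rt
Reagents that add atoms: N,O-dimethylhydroxylamine hydrochloride, CNOC.Cl
Why: Weinreb amide formation through the acyl imidazole needs neither strong base nor a ketene-prone acid chloride, so the β,γ-alkene should not move into conjugation.

**Step 4**
Reactants: 7 2,3-bis(trimethylstannyl)buta-1,3-diene; 10 N-methoxy-N,4-dimethylpent-3-enamide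
Product: 12 7-methyl-3-methylidene-2-(trimethylstannyl)octa-1,6-dien-4-one, via stannyl dienyllithium 11 (not isolated)
Conditions: MeLi (1.0 equiv), THF, −78 °C; then 10, −78 °C; cold aq NH4Cl; product used at once
Reagents that add atoms: none
Why: Tin–lithium exchange with one equivalent of MeLi should stop at the monolithio stage, and the Weinreb ketone synthesis holds the adduct as a chelated tetrahedral intermediate until the cold quench, so no over-addition or conjugate addition to the new dienone is expected.

**Step 5**
Reactants: 12 7-methyl-3-methylidene-2-(trimethylstannyl)octa-1,6-dien-4-one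
Product: 13 (4S)-7-methyl-3-methylidene-2-(trimethylstannyl)octa-1,6-dien-4-ol
Conditions: (R)-1-methyl-3,3-diphenyltetrahydro-1H,3H-pyrrolo[1,2-c][1,3,2]oxazaborole ((R)-Me-CBS, 0.2 equiv), catecholborane, toluene, −78 °C; MeOH, then aqueous work-up
Reagents that add atoms: none
Why: In the Corey–Bakshi–Shibata reduction the α-branched dienyl group acts as the large substituent and the CH2 group as the small one, so the (R)-catalyst should deliver hydride to the face that gives the (S)-alcohol, and catecholborane at −78 °C leaves the alkenes and the C–Sn bond alone.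

**Step 6**
Reactants: 13 (4S)-7-methyl-3-methylidene-2-(trimethylstannyl)octa-1,6-dien-4-ol
Product: 14 tert-butyl(dimethyl){[(4S)-7-methyl-3-methylidene-2-(trimethylstannyl)octa-1,6-dien-4-yl]oxy}silane
Conditions: TBSCl, imidazole, DMF, rt
Reagents that add atoms: tert-butyldimethylsilyl chloride, CC(C)(C)[Si](C)(C)Cl
Why: Imidazole-mediated O-silylation is non-acidic, so protodestannylation is avoided, and the C–O bond at the stereocentre is not touched.

**Step 7**
Reactants: 14 tert-butyl(dimethyl){[(4S)-7-methyl-3-methylidene-2-(trimethylstannyl)octa-1,6-dien-4-yl]oxy}silane; 4 3-methoxy-4-methylcyclobut-3-ene-1,2-dione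
Product: 16 4-[(4S)-4-(tert-butyldimethylsilyloxy)-7-methyl-3-methylideneocta-1,6-dien-2-yl]-4-hydroxy-3-methoxy-2-methylcyclobut-2-en-1-one (both carbinol epimers), via dienyllithium 15 (not isolated)
Conditions: MeLi, THF, −78 °C; then 4, THF, −78 °C; aq NH4Cl at −78 °C
Reagents that add atoms: none
Why: After tin–lithium exchange the vinyllithium should add 1,2 to the carbonyl flanked by C–OMe, because the other carbonyl is deactivated as a vinylogous ester, and keeping everything at −78 °C keeps 1,4 O→C silyl migration slower than carbonyl addition.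

**Step 8**
Reactants: 16 4-[(4S)-4-(tert-butyldimethylsilyloxy)-7-methyl-3-methylideneocta-1,6-dien-2-yl]-4-hydroxy-3-methoxy-2-methylcyclobut-2-en-1-one
Product: 19 5-[(3S)-3-(tert-butyldimethylsilyloxy)-6-methylhepta-1,5-dien-2-yl]-3-methoxy-2-methylbenzene-1,4-diol, via dienylketene 17 (not isolated), via cyclohexadienone 18 (not isolated)
Conditions: toluene (degassed, 0.01 M), 110 °C, Ar
Reagents that add atoms: none
Why: Heat should break the C1–C4 bond of the cyclobutenone in a strain-releasing conrotatory 4π opening, the (Z)-dienylketene 17 then bonds its ketene carbon to the terminal CH2 of the vinyl unit attached to the former carbinol carbon, and enolisation of 18 gives the arene. This is the Moore rearrangement of 4-alkenyl-4-hydroxycyclobutenones, applied here to a buta-1,3-dien-2-yl substituent. The single new ring, the six-membered carbocycle, is closed by a disrotatory 6π electrocyclisation (one new C–C bond), and aromatisation makes the sequence irreversible. No stereocentre is created: the carbinol carbon becomes sp2, so both epimers converge, and the (S)-silyloxy centre is a spectator with no ionisable or acidic bond under neutral thermolysis. The selectivity needed is torquoselectivity, and the donor hydroxyl secures it by rotating outward and turning the dienyl group toward the ketene, while the second methylene is only cross-conjugated and cannot join a linear triene, so one closure alone is open. Ring regiochemistry was fixed in step 7, and dilution under argon should suppress Diels–Alder capture of the diene by any quinone formed prematurely.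

**Step 9**
Reactants: 19 5-[(3S)-3-(tert-butyldimethylsilyloxy)-6-methylhepta-1,5-dien-2-yl]-3-methoxy-2-methylbenzene-1,4-diol
Product: 20 5-[(3S)-3-(tert-butyldimethylsilyloxy)-6-methylhepta-1,5-dien-2-yl]-3-methoxy-2-methylcyclohexa-2,5-diene-1,4-dione
Conditions: Ag2O, MgSO4, Et2O, rt, dark
Reagents that add atoms: none
Why: Heterogeneous two-electron hydroquinone-to-quinone oxidation with Ag2O is neutral and should leave the alkenes, the silyl ether and the stereocentre untouched.

**Step 10**
Reactants: 20 5-[(3S)-3-(tert-butyldimethylsilyloxy)-6-methylhepta-1,5-dien-2-yl]-3-methoxy-2-methylcyclohexa-2,5-diene-1,4-dione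
Product: 21 5-[(3S)-3-hydroxy-6-methylhepta-1,5-dien-2-yl]-3-methoxy-2-methylcyclohexa-2,5-diene-1,4-dione
Conditions: HF·pyridine, pyridine, THF, 0 °C → rt (polyethylene vessel)
Reagents that add atoms: none
Why: Buffered fluoride-mediated Si–O cleavage avoids the basic fluoride sources that a methoxyquinone does not tolerate, is too weakly acidic to protonate the prenyl alkene, and leaves the C–O bond of the stereocentre intact.

**Step 11**
Reactants: 21 5-[(3S)-3-hydroxy-6-methylhepta-1,5-dien-2-yl]-3-methoxy-2-methylcyclohexa-2,5-diene-1,4-dione; 22 angelic acid [(2Z)-2-methylbut-2-enoic acid]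
Product: 24 (3S)-2-(5-methoxy-4-methyl-3,6-dioxocyclohexa-1,4-dien-1-yl)-6-methylhepta-1,5-dien-3-yl (2Z)-2-methylbut-2-enoate, via mixed anhydride 23 (not isolated)
Conditions: 22, 2,4,6-Cl3C6H2COCl, Et3N, toluene, rt; then 21, toluene, 70 °C
Reagents that add atoms: none
Why: In this Yamaguchi-type mixed-anhydride esterification, run without a nucleophilic catalyst, the alcohol should attack the less hindered angeloyl carbonyl; leaving out DMAP removes the addition–elimination path from angelate to tiglate, and acyl transfer to oxygen retains the (S)-configuration.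

**Compound list**
1 | dimethyl squarate (3,4-dimethoxycyclobut-3-ene-1,2-dione) | COC1=C(OC)C(=O)C1=O | starting material
2 | lithium 2,3-dimethoxy-1-methyl-4-oxocyclobut-2-en-1-olate | [Li+].[O-]C1(C)C(OC)=C(OC)C1=O | intermediate
3 | 2,3-dimethoxy-1-methyl-4-oxocyclobut-2-en-1-yl trifluoroacetate | O=C1C(OC)=C(OC)C1(C)OC(=O)C(F)(F)F | intermediate
4 | 3-methoxy-4-methylcyclobut-3-ene-1,2-dione | COC1=C(C)C(=O)C1=O | intermediate
5 | 1,4-dichlorobut-2-yne | ClCC#CCCl | starting material
6 | (1-chlorobuta-2,3-dien-2-yl)trimethylstannane | ClCC(=C=C)[Sn](C)(C)C | intermediate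
7 | 2,3-bis(trimethylstannyl)buta-1,3-diene | C=C([Sn](C)(C)C)C(=C)[Sn](C)(C)C | intermediate
8 | 4-methylpent-3-enoic acid | CC(C)=CCC(=O)O | starting material
9 | 1-(1H-imidazol-1-yl)-4-methylpent-3-en-1-one | CC(C)=CCC(=O)n1ccnc1 | intermediate
10 | N-methoxy-N,4-dimethylpent-3-enamide | CC(C)=CCC(=O)N(C)OC | intermediate
11 | [3-(trimethylstannyl)buta-1,3-dien-2-yl]lithium | [Li]C(=C)C(=C)[Sn](C)(C)C | intermediate
12 | 7-methyl-3-methylidene-2-(trimethylstannyl)octa-1,6-dien-4-one | C=C([Sn](C)(C)C)C(=C)C(=O)CC=C(C)C | intermediate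
13 | (4S)-7-methyl-3-methylidene-2-(trimethylstannyl)octa-1,6-dien-4-ol | C=C([Sn](C)(C)C)C(=C)[C@H](CC=C(C)C)O | intermediate
14 | tert-butyl(dimethyl){[(4S)-7-methyl-3-methylidene-2-(trimethylstannyl)octa-1,6-dien-4-yl]oxy}silane | C=C([Sn](C)(C)C)C(=C)[C@H](CC=C(C)C)O[Si](C)(C)C(C)(C)C | intermediate
15 | [(4S)-4-(tert-butyldimethylsilyloxy)-7-methyl-3-methylideneocta-1,6-dien-2-yl]lithium | [Li]C(=C)C(=C)[C@H](CC=C(C)C)O[Si](C)(C)C(C)(C)C | intermediate
16 | 4-[(4S)-4-(tert-butyldimethylsilyloxy)-7-methyl-3-methylideneocta-1,6-dien-2-yl]-4-hydroxy-3-methoxy-2-methylcyclobut-2-en-1-one | O=C1C(C)=C(OC)C1(O)C(=C)C(=C)[C@H](CC=C(C)C)O[Si](C)(C)C(C)(C)C | intermediate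
17 | (3Z,7S)-7-(tert-butyldimethylsilyloxy)-4-hydroxy-3-methoxy-2,10-dimethyl-5,6-dimethylideneundeca-1,3,9-trien-1-one (dienylketene) | O=C=C(C)/C(OC)=C(O)\C(=C)C(=C)[C@H](CC=C(C)C)O[Si](C)(C)C(C)(C)C | intermediate
18 | 5-[(3S)-3-(tert-butyldimethylsilyloxy)-6-methylhepta-1,5-dien-2-yl]-4-hydroxy-3-methoxy-2-methylcyclohexa-2,4-dien-1-one | O=C1CC(C(=C)[C@H](CC=C(C)C)O[Si](C)(C)C(C)(C)C)=C(O)C(OC)=C1C | intermediate
19 | 5-[(3S)-3-(tert-butyldimethylsilyloxy)-6-methylhepta-1,5-dien-2-yl]-3-methoxy-2-methylbenzene-1,4-diol | C=C(c1cc(O)c(C)c(OC)c1O)[C@H](CC=C(C)C)O[Si](C)(C)C(C)(C)C | intermediate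
20 | 5-[(3S)-3-(tert-butyldimethylsilyloxy)-6-methylhepta-1,5-dien-2-yl]-3-methoxy-2-methylcyclohexa-2,5-diene-1,4-dione | C=C(C1=CC(=O)C(C)=C(OC)C1=O)[C@H](CC=C(C)C)O[Si](C)(C)C(C)(C)C | intermediate
21 | 5-[(3S)-3-hydroxy-6-methylhepta-1,5-dien-2-yl]-3-methoxy-2-methylcyclohexa-2,5-diene-1,4-dione | C=C(C1=CC(=O)C(C)=C(OC)C1=O)[C@H](CC=C(C)C)O | intermediate
22 | angelic acid, (2Z)-2-methylbut-2-enoic acid | O=C(O)/C(C)=C\C | starting material
23 | (2Z)-2-methylbut-2-enoic 2,4,6-trichlorobenzoic anhydride | O=C(OC(=O)c1c(Cl)cc(Cl)cc1Cl)/C(C)=C\C | intermediate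
24 | (3S)-2-(5-methoxy-4-methyl-3,6-dioxocyclohexa-1,4-dien-1-yl)-6-methylhepta-1,5-dien-3-yl (2Z)-2-methylbut-2-enoate | C=C(C1=CC(=O)C(C)=C(OC)C1=O)[C@H](CC=C(C)C)OC(=O)/C(C)=C\C | target

**Step count**
- Total: 11 steps.
- Longest linear sequence: 9 steps (5 → 7 → 12 → 13 → 14 → 16 → 19 → 20 → 21 → 24).

**Steps most likely to fail**

**1. Step 8 (key step).**
- Risk: some ring opening may occur with the hydroxyl turning inward, followed by lactonisation of the ketene. The 2,3-disubstituted diene may self-condense thermally by Diels–Alder reaction. Traces of air may oxidise the hot hydroquinone, which then undergoes cycloaddition with unreacted diene.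
- Fallback: it sets out from 15 and 4 and returns at 20. The lithium alkoxide formed on addition is silylated in the same flask with Me3SiCl to give the 4-trimethylsilyloxy cyclobutenone F1. This has no free hydroxyl to trap the ketene and still carries an outward-rotating oxygen donor. Thermolysis in toluene should give the mono-silylated hydroquinone F2, which cannot be oxidised by air in the hot solution. (NH4)2Ce(NO3)6 in aqueous MeCN at 0 °C then takes F2 directly to 20.

**2. Step 4.**
- Risk: the vinyllithium may abstract a proton from the doubly activated CH2 of the amide instead of adding. The cross-conjugated 2-acyl diene may dimerise by Diels–Alder reaction on concentration. The liberated amine may add in conjugate fashion during work-up.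
- Fallback: it sets out from 10 and 7, returns at 13 and never passes through a dienone. i-Bu2AlH (THF, −78 °C) reduces 10 to 4-methylpent-3-enal F3. Reagent 11, made from 7 and MeLi as before, adds to it to give the racemic dienol F4. A Sharpless kinetic resolution follows (Ti(OiPr)4, D-(−)-diisopropyl tartrate, t-BuOOH, 4 Å sieves, CH2Cl2, −20 °C, taken just past half conversion). It should epoxidise the (R)-enantiomer to the epoxy alcohol F5 and leave (S)-13 for separation.

**3. Step 11.**
- Risk: the activated angeloyl unit may isomerise from Z to E. Acylation of the hindered allylic alcohol may be slow. The vinylquinone may erode thermally or under amine during the long heating.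
- Fallback: it sets out from 19 and returns at 24, so that deprotection and acylation are done on a robust arene.
  - MeI and K2CO3 in acetone under argon give the hydroquinone dimethyl ether F6.
  - Bu4NF in THF gives the free alcohol F7.
  - Deprotonation with LiN(SiMe3)2 at −78 °C and acylation of the alkoxide with 23 gives the aryl angelate F8 at low temperature, without a nucleophilic catalyst.
  - Oxidative demethylation with (NH4)2Ce(NO3)6 in aqueous MeCN at 0 °C unmasks the para-quinone, keeps the central methoxy group, and gives 24.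

**Further compounds**
F1 | step 8 | 4-[(4S)-4-(tert-butyldimethylsilyloxy)-7-methyl-3-methylideneocta-1,6-dien-2-yl]-3-methoxy-2-methyl-4-(trimethylsilyloxy)cyclobut-2-en-1-one | O=C1C(C)=C(OC)C1(O[Si](C)(C)C)C(=C)C(=C)[C@H](CC=C(C)C)O[Si](C)(C)C(C)(C)C
F2 | step 8 | 5-[(3S)-3-(tert-butyldimethylsilyloxy)-6-methylhepta-1,5-dien-2-yl]-3-methoxy-2-methyl-4-(trimethylsilyloxy)phenol | C=C(c1cc(O)c(C)c(OC)c1O[Si](C)(C)C)[C@H](CC=C(C)C)O[Si](C)(C)C(C)(C)C
F3 | step 4 | 4-methylpent-3-enal | CC(C)=CCC=O
F4 | step 4 | rac-7-methyl-3-methylidene-2-(trimethylstannyl)octa-1,6-dien-4-ol | C=C([Sn](C)(C)C)C(=C)C(O)CC=C(C)C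
F5 | step 4 | (1R)-4-methyl-1-{(2S)-2-[1-(trimethylstannyl)ethenyl]oxiran-2-yl}pent-3-en-1-ol | O[C@H](CC=C(C)C)[C@@]1(CO1)C(=C)[Sn](C)(C)C
F6 | step 11 | tert-butyl(dimethyl){[(3S)-6-methyl-2-(2,3,5-trimethoxy-4-methylphenyl)hepta-1,5-dien-3-yl]oxy}silane | C=C(c1cc(OC)c(C)c(OC)c1OC)[C@H](CC=C(C)C)O[Si](C)(C)C(C)(C)C
F7 | step 11 | (3S)-6-methyl-2-(2,3,5-trimethoxy-4-methylphenyl)hepta-1,5-dien-3-ol | C=C(c1cc(OC)c(C)c(OC)c1OC)[C@H](CC=C(C)C)O
F8 | step 11 | (3S)-6-methyl-2-(2,3,5-trimethoxy-4-methylphenyl)hepta-1,5-dien-3-yl (2Z)-2-methylbut-2-enoate | C=C(c1cc(OC)c(C)c(OC)c1OC)[C@H](CC=C(C)C)OC(=O)/C(C)=C\C
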